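A time of 6.97 h is what E needs, late in the zeta run, to fall by a factor of e. This e-folding time, read from the logarithm of E, is the number to follow through the zeta flask, which is the flask asked about.

the same everywhere: J 25 mM; D 34 mM
- zeta: E 1 M; Q 1.5 M; the very flask that is asked about, followed so far
- epsilon: E 0.50 M; Q 1.5 M; run made earlier
- flask: E 1.0 M; Q 1.50 M; time 15 h; volume of the second phase over the first 0.50

- zeta (time / h: E / %, X / %): 0.333: 94.0, 6.4; 0.833: 84.5, 16.6; 1.50: 73.4, 25.7; 2.50: 62.0, 37.5; 3.00: 56.9, 42.7; 5.00: 42.7, 57.1
- epsilon (time / h: E / %, X / %): 0.417: 91.8, 9.2; 1.33: 75.2, 25.1; 2.00: 65.2, 35.9; 3.00: 53.6, 46.3; 5.00: 37.3, 62.7; 6.00: 31.0, 69.4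

(readings scatter by 0.5 percentage points)

- in the second phase: Q, L; everything else is in the first
- charges count per volume of the first phase; a concentration in a rate is the amount of a species over the volume of its own phase; every rate counts per litre of the first phase
- the analysis behind the earlier runs scatters by 0.5 percentage points, standard deviation
- steps under discussion: J + Q <-> G + L; E + G -> X + J; D + G <-> Z
- the earlier runs hold the two phases in the same ratio of volumes as the flask asked about

- the species in which most of what was charged as E, at 15 h sits (E / X)
- the largest share itself, whichever of these holds it, in percent of the E charged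

In the first instants J takes up Q across the phases and gives G and L; G turns E into X and returns J, while D holds part of G as Z. The loss of E reads as pseudo-first-order, with an e-folding time that drifts.

In the middle L grows and Q falls. If the first step stands near its balance and D stays near its charge, G over J goes as Q over L, so the catalyst counted over G, and with it the e-folding time, is a straight line in L/Q. From 3.00 h to 6.00 h the epsilon run has an e-folding time of 5.48 h at a ratio of L to Q of 0.239, while the zeta run, from 3.00 h to 5.00 h, is slower with 6.97 h at 0.499. These readings put the rise of the line at 5.73 h per unit of ratio, the salt lag, from 4.11 h at zero ratio.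

Towards the end, zeta starts from a ratio of 0.615 at 5.00 h. Frozen there, the line leaves E at 11.5 % by 15 h, a ratio of 1.44. The mean ratio gives 9.99 h, so this reckoning ends with E at 15.7 % and X at 84.3 %.

The forecast names X at 85 %, above this reckoning, on the ground that “the two runs agree at equal L/Q”.

The flask gives X at 86.1 %, with E at 13.9 %. At 15.0 h the catalyst stands as J 57.1 %, G 27.3 % and Z 15.6 %. From the reading at 5.00 h onward the mean e-folding time of E comes out at 8.88 h, under the 9.99 h that the line with the salt lag of 5.73 h gave. The epsilon recipe carried to 15 h runs from a ratio of 0.301 to 0.452. The same reckoning gives it 6.27 h and X at 92.6 %; the simulated epsilon flask holds X at 92.9 % at that time.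

    J + Q ⇌ G + L (K = 0.669, k = 0.0342 L mol⁻¹ s⁻¹)
    E + G → X + J (k = 0.00390 L mol⁻¹ s⁻¹)
    D + G ⇌ Z, settled at all times (K = 19.0 L mol⁻¹)

The numbers in the tables stem from a simulated flask for substances that don't exist; scatter was added.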